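**Retrosynthetic overview**

1. Target ⇒ enone diester (last step: Morita–Baylis–Hillman hydroxymethylation with formaldehyde) ⇒ its dimethyl ketal ⇒ ring C5 alcohol + angelic acid.
2. Key disconnection: the isopropyl–ring bond, the C5 carbinol and the epoxyangelate ester go back in one operation to a cis-2,3-epoxy-1-isopropylcyclohexenol ketal and (2R,3R)-2,3-dimethyloxirane-2-carbaldehyde (semipinacol 1,2-isopropyl shift relayed into an Evans–Tishchenko reduction).
3. Epoxy alcohol ⇒ desymmetrising hydroxyl-directed epoxidation of achiral 1-isopropyl-4,4-dimethoxycyclohexa-2,5-dien-1-ol ⇒ p-benzoquinone mono(dimethyl ketal) + isopropylmagnesium chloride.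
4. Epoxy aldehyde ⇒ Sharpless epoxidation, then oxidation, of angelyl alcohol ⇒ angelic acid (also the angelate source).
5. Ring order: side-chain oxirane first (step 2); the carbocycle is bought and never opened; a ring-fused oxirane is made in step 5 and consumed in step 6.

Assumption: 4,4-dimethoxycyclohexa-2,5-dien-1-one is bought; it is p-benzoquinone with one carbonyl protected as a dimethyl ketal, and this protecting group is taken off in step 8.

Assumption: the bishydroxamic acid ligand is used as the enantiomer that gives the (1R,2S,6S)-epoxide in step 5; the sense of induction is to be established on the first run.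

**Route**

Step 1
Reactants: 1 (2Z)-2-methylbut-2-enoic acid (angelic acid)
Product: 2 (2Z)-2-methylbut-2-en-1-ol
Conditions: LiAlH4, Et2O, 0 °C to rt; then H2O
Reagents that add atoms: none
Why: Hydride reduction of the carboxylic acid gives the primary allylic alcohol without reducing or isomerising the trisubstituted Z-alkene.

Step 2
Reactants: 2 (2Z)-2-methylbut-2-en-1-ol
Product: 3 [(2S,3R)-2,3-dimethyloxiran-2-yl]methanol
Conditions: Ti(OiPr)4 (10 mol%), L-(+)-diisopropyl tartrate (12 mol%), tBuOOH, 4 Å MS, CH2Cl2, −20 °C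
Reagents that add atoms: tert-butyl hydroperoxide, CC(C)(C)OO
Why: Sharpless asymmetric epoxidation delivers oxygen stereospecifically syn to one alkene face chosen by the L-(+)-tartrate (same face as for nerol), so the Z-geometry becomes the cis relation of the C3 methyl and CH2OH and both oxirane centres are set as (2S,3R).

Step 3
Reactants: 3 [(2S,3R)-2,3-dimethyloxiran-2-yl]methanol
Product: 4 (2R,3R)-2,3-dimethyloxirane-2-carbaldehyde
Conditions: TEMPO (10 mol%), PhI(OAc)2, CH2Cl2, rt; used as a dried solution
Reagents that add atoms: none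
Why: Oxoammonium (TEMPO) oxidation stops at the aldehyde and spares the epoxide, the α-carbon is quaternary and cannot epimerise, and the C2 descriptor changes from S to R only through CIP priorities.

Step 4
Reactants: 5 4,4-dimethoxycyclohexa-2,5-dien-1-one, 6 isopropylmagnesium chloride
Product: 7 4,4-dimethoxy-1-(propan-2-yl)cyclohexa-2,5-dien-1-ol
Conditions: CeCl3, THF, −78 °C; then pH 7 buffer
Reagents that add atoms: none
Why: Grignard 1,2-addition to the dienone carbonyl of the quinone monoketal (CeCl3 suppresses reduction and conjugate addition) gives the achiral, mirror-symmetric tertiary bis-allylic alcohol.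

Step 5
Reactants: 7 4,4-dimethoxy-1-(propan-2-yl)cyclohexa-2,5-dien-1-ol
Product: 8 (1R,2S,6S)-5,5-dimethoxy-2-(propan-2-yl)-7-oxabicyclo[4.1.0]hept-3-en-2-ol
Conditions: Hf(OtBu)4 (10 mol%), enantiopure trans-N,N'-(cyclohexane-1,2-diyl)bis(N-hydroxy-2,2-diphenylacetamide) (12 mol%, the enantiomer giving 8), cumene hydroperoxide, 4 Å MS, toluene, 0 °C
Reagents that add atoms: cumene hydroperoxide, CC(C)(OO)c1ccccc1
Why: Hydroxyl-directed asymmetric epoxidation with a tetravalent hafnium bishydroxamate catalyst (a system used for tertiary allylic alcohols) delivers oxygen syn to the metal-bound OH, which fixes the relative configuration, while the ligand chooses between the two enantiotopic alkenes (desymmetrisation) and so sets C1, C2 and C6; further epoxidation of the minor enantiomer raises the ee.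

Step 6
Reactants: 8 (1R,2S,6S)-5,5-dimethoxy-2-(propan-2-yl)-7-oxabicyclo[4.1.0]hept-3-en-2-ol, 4 (2R,3R)-2,3-dimethyloxirane-2-carbaldehyde
Product: 10 (1S,5R,6R)-5-hydroxy-2,2-dimethoxy-6-(propan-2-yl)cyclohex-3-en-1-yl (2R,3R)-2,3-dimethyloxirane-2-carboxylate, via hydroxy ketone 9 (not isolated)
Conditions: 4 (3 equiv), SmI2 (30 mol%), ClCH2CH2Cl/THF, −10 °C to 40 °C
Reagents that add atoms: none
Why: Proposed new method: the trivalent samarium species formed from SmI2 and 4 binds the tertiary alkoxide of 8 and chelates the cis-epoxide oxygen, so the C1–O bond is polarised while the alkoxide pushes and the isopropyl group, held anti-periplanar to that bond, shifts from C2 to C1 with inversion (semipinacol 1,2-shift, stereospecific, placing isopropyl trans to the retained C–O bond, the ring bond not being anti-periplanar); the samarium aldolate of 9 then adds 4 to give a hemiacetal on the β-oxygen that transfers hydride intramolecularly to the new ketone from the face of that oxygen (Evans–Tishchenko reduction, 1,3-anti), which sets the carbinol cis to isopropyl and leaves the epoxyangelate on the right oxygen without a separate esterification of a base-sensitive β-hydroxy ketone; the closest known reactions are the SmI2-catalysed tandem semipinacol/Tishchenko reaction of α-hydroxy epoxides that have fully substituted migration termini with simple aldehydes, and the Evans–Tishchenko reduction of β-hydroxy ketones, whereas a secondary terminus, a substrate carrying an acid-labile allylic ketal and a chiral α,β-epoxy aldehyde as hydride donor and acyl source are untested.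

Step 7
Reactants: 10 (1S,5R,6R)-5-hydroxy-2,2-dimethoxy-6-(propan-2-yl)cyclohex-3-en-1-yl (2R,3R)-2,3-dimethyloxirane-2-carboxylate, 1 (2Z)-2-methylbut-2-enoic acid
Product: 12 (1S,5R,6R)-2,2-dimethoxy-5-{[(2Z)-2-methylbut-2-enoyl]oxy}-6-(propan-2-yl)cyclohex-3-en-1-yl (2R,3R)-2,3-dimethyloxirane-2-carboxylate, via mixed anhydride 11 (not isolated)
Conditions: 1, 2,4,6-Cl3C6H2COCl, Et3N, toluene, rt; then 10, 80 °C (no DMAP)
Reagents that add atoms: none
Why: Yamaguchi esterification through the preformed mixed anhydride acylates the hindered allylic alcohol with retention at C5 and, without a nucleophilic amine catalyst, avoids Z to E isomerisation of the angeloyl group; ketal, epoxide and the first ester are inert.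

Step 8
Reactants: 12 (1S,5R,6R)-2,2-dimethoxy-5-{[(2Z)-2-methylbut-2-enoyl]oxy}-6-(propan-2-yl)cyclohex-3-en-1-yl (2R,3R)-2,3-dimethyloxirane-2-carboxylate
Product: 13 (1S,5R,6R)-5-{[(2Z)-2-methylbut-2-enoyl]oxy}-2-oxo-6-(propan-2-yl)cyclohex-3-en-1-yl (2R,3R)-2,3-dimethyloxirane-2-carboxylate
Conditions: oxalic acid (cat.), THF/H2O, rt
Reagents that add atoms: water, O
Why: Mild acid hydrolysis of the allylic dimethyl ketal (acetal hydrolysis) unveils the enone while the electron-poor glycidic epoxide and both esters survive, and C1 next to the new ketone already carries its acyloxy group in the thermodynamically preferred equatorial position.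

Step 9
Reactants: 13 (1S,5R,6R)-5-{[(2Z)-2-methylbut-2-enoyl]oxy}-2-oxo-6-(propan-2-yl)cyclohex-3-en-1-yl (2R,3R)-2,3-dimethyloxirane-2-carboxylate, 14 formaldehyde
Product: 15 (1S,5R,6R)-3-(hydroxymethyl)-5-{[(2Z)-2-methylbut-2-enoyl]oxy}-2-oxo-6-(propan-2-yl)cyclohex-3-en-1-yl (2R,3R)-2,3-dimethyloxirane-2-carboxylate (CNP0293054.1)
Conditions: 37% aq. HCHO, imidazole (1 equiv), THF/1 M aq. NaHCO3, rt
Reagents that add atoms: none
Why: Morita–Baylis–Hillman reaction (reversible conjugate addition of imidazole at C4, aldol addition of the enolate to formaldehyde at C3, loss of imidazole) gives the 2-(hydroxymethyl)enone with the primary alcohol free, forms no stereocentre and is mild enough for the esters and the epoxide.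

**Compound list**

1 | (2Z)-2-methylbut-2-enoic acid (angelic acid) | C/C=C(/C)C(=O)O | starting material
2 | (2Z)-2-methylbut-2-en-1-ol | C/C=C(/C)CO | intermediate
3 | [(2S,3R)-2,3-dimethyloxiran-2-yl]methanol | OC[C@]1(C)O[C@@H]1C | intermediate
4 | (2R,3R)-2,3-dimethyloxirane-2-carbaldehyde | O=C[C@]1(C)O[C@@H]1C | intermediate
5 | 4,4-dimethoxycyclohexa-2,5-dien-1-one | COC1(OC)C=CC(=O)C=C1 | starting material
6 | isopropylmagnesium chloride | CC(C)[Mg]Cl | starting material
7 | 4,4-dimethoxy-1-(propan-2-yl)cyclohexa-2,5-dien-1-ol | CC(C)C1(O)C=CC(OC)(OC)C=C1 | intermediate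
8 | (1R,2S,6S)-5,5-dimethoxy-2-(propan-2-yl)-7-oxabicyclo[4.1.0]hept-3-en-2-ol (OH and epoxide cis, isopropyl anti to the epoxide) | O[C@@]1(C(C)C)C=CC(OC)(OC)[C@H]2O[C@@H]12 | intermediate
9 | (5S,6S)-5-hydroxy-4,4-dimethoxy-6-(propan-2-yl)cyclohex-2-en-1-one (OH and isopropyl trans; not isolated) | O=C1C=CC(OC)(OC)[C@@H](O)[C@@H]1C(C)C | intermediate
10 | (1S,5R,6R)-5-hydroxy-2,2-dimethoxy-6-(propan-2-yl)cyclohex-3-en-1-yl (2R,3R)-2,3-dimethyloxirane-2-carboxylate | O[C@@H]1C=CC(OC)(OC)[C@@H](OC(=O)[C@]2(C)O[C@@H]2C)[C@@H]1C(C)C | intermediate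
11 | (2Z)-2-methylbut-2-enoic 2,4,6-trichlorobenzoic anhydride (not isolated) | C/C=C(/C)C(=O)OC(=O)c1c(Cl)cc(Cl)cc1Cl | intermediate
12 | (1S,5R,6R)-2,2-dimethoxy-5-{[(2Z)-2-methylbut-2-enoyl]oxy}-6-(propan-2-yl)cyclohex-3-en-1-yl (2R,3R)-2,3-dimethyloxirane-2-carboxylate | C/C=C(/C)C(=O)O[C@@H]1C=CC(OC)(OC)[C@@H](OC(=O)[C@]2(C)O[C@@H]2C)[C@@H]1C(C)C | intermediate
13 | (1S,5R,6R)-5-{[(2Z)-2-methylbut-2-enoyl]oxy}-2-oxo-6-(propan-2-yl)cyclohex-3-en-1-yl (2R,3R)-2,3-dimethyloxirane-2-carboxylate | C/C=C(/C)C(=O)O[C@@H]1C=CC(=O)[C@@H](OC(=O)[C@]2(C)O[C@@H]2C)[C@@H]1C(C)C | intermediate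
14 | formaldehyde | C=O | starting material
15 | (1S,5R,6R)-3-(hydroxymethyl)-5-{[(2Z)-2-methylbut-2-enoyl]oxy}-2-oxo-6-(propan-2-yl)cyclohex-3-en-1-yl (2R,3R)-2,3-dimethyloxirane-2-carboxylate | C/C=C(/C)C(=O)O[C@@H]1C=C(CO)C(=O)[C@@H](OC(=O)[C@]2(C)O[C@@H]2C)[C@@H]1C(C)C | target

**Step count and risks**

Total step count: 9. Longest linear sequence: 7 (steps 1, 2, 3, 6, 7, 8, 9).

Most likely to fail, first: step 6 (the proposed new step). The migration terminus is secondary, so trivalent samarium may be too weak a Lewis acid for the 1,2-shift. Stronger activation endangers the allylic ketal, and hydroxy ketone 9 can lose water to a dienone before it is reduced. Fallback with known reactions only: it sets out from 8. Silylation (TMSCl, imidazole, DMF) gives {[(1R,2S,6S)-5,5-dimethoxy-2-(propan-2-yl)-7-oxabicyclo[4.1.0]hept-3-en-2-yl]oxy}trimethylsilane F1. The classical Lewis-acid pinacol-type rearrangement of this 2,3-epoxy silyl ether (BF3·OEt2, CH2Cl2, −78 °C, NaHCO3 quench, silicon lost as the fluoride) gives 9 as an isolated compound. A separate SmI2-catalysed Evans–Tishchenko reduction of 9 with 4 then comes back to the route at 10.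

Second: step 5. The catalyst has to distinguish two cis-disubstituted ring alkenes of a tertiary dienol that also carries a ketal, and the level of induction is not secured. Fallback: it sets out from 7. Achiral hydroxyl-directed epoxidation (VO(acac)2, tBuOOH, CH2Cl2) gives the racemic cis-epoxy alcohol, that is 8 together with its enantiomer (1S,2R,6R)-5,5-dimethoxy-2-(propan-2-yl)-7-oxabicyclo[4.1.0]hept-3-en-2-ol F2. The racemate is taken through step 6 with enantiopure 4, which now serves as the resolving agent. There F2 passes through (5R,6R)-5-hydroxy-4,4-dimethoxy-6-(propan-2-yl)cyclohex-2-en-1-one F3 to the diastereomeric ester (1R,5S,6S)-5-hydroxy-2,2-dimethoxy-6-(propan-2-yl)cyclohex-3-en-1-yl (2R,3R)-2,3-dimethyloxirane-2-carboxylate F4. 10 and F4 are diastereomers and are separated by chromatography, so the route is rejoined at 10. The same separation removes the diastereomers that arise from any minor enantiomer of 4 or 8 in the main route.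

Third: step 9. The aqueous base and nucleophilic catalyst may hydrolyse or shift an ester, or the reaction may stall on the γ-acyloxy enone. Fallback: it sets out from 13. α-Iodination (I2, pyridine, CH2Cl2, rt) gives (1S,5S,6R)-3-iodo-5-{[(2Z)-2-methylbut-2-enoyl]oxy}-2-oxo-6-(propan-2-yl)cyclohex-3-en-1-yl (2R,3R)-2,3-dimethyloxirane-2-carboxylate F5. Stille coupling with (tributylstannyl)methanol Bu3SnCH2OH (Pd(PPh3)4, CuI, dioxane, 80 °C, neutral conditions) then comes back to the route at 15.

Further compounds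
F1 | step 6 | {[(1R,2S,6S)-5,5-dimethoxy-2-(propan-2-yl)-7-oxabicyclo[4.1.0]hept-3-en-2-yl]oxy}trimethylsilane | C[Si](C)(C)O[C@@]1(C(C)C)C=CC(OC)(OC)[C@H]2O[C@@H]12
F2 | step 5 | (1S,2R,6R)-5,5-dimethoxy-2-(propan-2-yl)-7-oxabicyclo[4.1.0]hept-3-en-2-ol | O[C@]1(C(C)C)C=CC(OC)(OC)[C@@H]2O[C@H]12
F3 | step 5 | (5R,6R)-5-hydroxy-4,4-dimethoxy-6-(propan-2-yl)cyclohex-2-en-1-one | O=C1C=CC(OC)(OC)[C@H](O)[C@H]1C(C)C
F4 | step 5 | (1R,5S,6S)-5-hydroxy-2,2-dimethoxy-6-(propan-2-yl)cyclohex-3-en-1-yl (2R,3R)-2,3-dimethyloxirane-2-carboxylate | O[C@H]1C=CC(OC)(OC)[C@H](OC(=O)[C@]2(C)O[C@@H]2C)[C@H]1C(C)C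
F5 | step 9 | (1S,5S,6R)-3-iodo-5-{[(2Z)-2-methylbut-2-enoyl]oxy}-2-oxo-6-(propan-2-yl)cyclohex-3-en-1-yl (2R,3R)-2,3-dimethyloxirane-2-carboxylate | C/C=C(/C)C(=O)O[C@@H]1C=C(I)C(=O)[C@@H](OC(=O)[C@]2(C)O[C@@H]2C)[C@@H]1C(C)C
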